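Substrate stands in both the step that makes target and the step that consumes it, so it cancels from their balance whatever the charge. What remains is a moving level, which we call the balance level: the target concentration at which making and loss by side product are equal.

| flask | substrate | reagent | time |
|---|---|---|---|
| blue | 0.20 mM | 0.200 mM | 50 s |
| violet | 0.30 mM | 0.200 mM | 50 s |
| amber | 0.50 mM | 0.200 mM | 50 s |
| ochre | 0.60 mM | 0.200 mM | 50 s |
    target ⇌ isomer of the product (K1 = 0.32, k1 = 0.031 s⁻¹)
    substrate + reagent → target, rate k2*[substrate]*[reagent]^1.5 (k2 = 5000 L¹·⁵ mol⁻¹·⁵ s⁻¹)
    substrate + target → side product (k3 = 56 L mol⁻¹ s⁻¹)
- percent here means substrate units held: one side product counts as two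
- "hardly changes" means that all values lie within two and a half points (for a concentration: within two and a half percent of the largest)
- run time (blue): 50 s
- [target] at the end for blue, violet, amber, ochre, in this order
- the shape of the row from first to last (hardly changes / rises, then falls / rises all the way / falls all the way / falls, then rises)

Before reckoning, we ask which numbers need to be good. An error in the making constant or the loss constant moves the balance level by the same fraction. The reagent charge counts more than in proportion, since it enters multiplied by its own square root. At equilibrium the isomer holds a quarter of the target and isomer pool, which lowers target but leaves the level alone. The isomer rate constant does not enter the level, and the pair relaxes in 5.42 s, much shorter than the run. On the level, substrate acts indirectly: it sets how fast reagent, and so the level, falls.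

Our reckoning, with substrate held at its charge, which makes the fall too steep:

balance level at the charge = 5000 L¹·⁵ mol⁻¹·⁵ s⁻¹ × 0.200 mM × √0.200 mM ÷ 56 L mol⁻¹ s⁻¹ = 0.253 mM

x = half × 5000 L¹·⁵ mol⁻¹·⁵ s⁻¹ × substrate × √0.200 mM × time: blue 0.354, ochre 1.06

reagent divides by (one plus x) squared, the level by (one plus x) cubed: blue 0.102 mM, ochre 0.0289 mM

In blue, reagent used comes to 0.0908 mM, less than the level, so by this reckoning target, which takes one reagent each, stays under it. In ochre, 0.153 mM is used, more than the level, so target can cross it. From blue to ochre, reagent used rises and the level falls, so we commit to a rise and then a fall, but to no row.

The forecast gave 0.05 mM, 0.057 mM, 0.062 mM and 0.06 mM, shape rises, then falls, adding: “the turnover between amber and ochre is small, so the shape is my less certain call”.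

The flasks gave 0.0483 mM, 0.0567 mM, 0.0588 mM and 0.0560 mM, shape rises, then falls.

In blue, making ran with 62.6% of the reagent left at 50.0 s, the level stood at 0.125 mM, higher than target, and target was still made 1.72 times faster than used up. In ochre, 29.7% of the reagent was left at the same time, the level stood at 0.0410 mM, lower than target, and target slipped from 9.92% at 25.0 s to 9.34% of the substrate charged. Violet ended with the level at 0.0916 mM, higher than its target, amber with the level at 0.0524 mM, lower than its target, and the row turns between them, at 0.42 mM.

Its constants are assumed; the run is a simulation.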